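**Plan**

1. Cuts: C6–C3' between ring B and the second dihydrobenzofuran, then C3–ring C, both as decarboxylative arylations of dihydrobenzofuran-3-carboxylic acids; then C2–C3 and C2'–C3' as carbene C–H insertions, back to aryldiazoacetates built on 2-bromoresorcinol.
2. Enabling feature: C3a of ring B lies between C4 (OH) and C7a (O1), and C3a' of ring E between C4' (OH) and C7a' (O1'). A carbene at C3 (C3') can therefore sit between two identical benzyl ethers; insertion into either closes the same O1–C2–C3 (O1'–C2'–C3') ring with ring A (ring D) on C2 (C2'), and the ether left over masks the C4 (C4') hydroxyl.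
3. Fragment 1: twin vanillyl ethers on 2-bromoresorcinol, diazoester, rhodium insertion (first dihydrofuran ring), ring C onto C3 by nickel catalysis, iodine onto C6 through iridium borylation.
4. Fragment 2: the same sequence with 4-silyloxybenzyl ethers, the styryl arm added by a Heck reaction before the diazoester is made, and the mirror-image rhodium catalyst (second dihydrofuran ring); C3'–C6 union by a second decarboxylative arylation; one fluoride step frees all phenols.
5. Stereochemistry: C2 and C2' from the two enantiomeric dirhodium carboxylates; C3 and C3' from capture of planar benzylic radicals trans to the aryl group on the neighbouring carbon; E alkene from the Heck step.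

Key step: step 6

Ring letters: A = guaiacyl ring on C2; B = benzo ring of the first dihydrobenzofuran (O1, C2, C3, C3a, C4–C7, C7a); C = 3,5-dihydroxyphenyl on C3; D = 4-hydroxyphenyl on C2'; E = benzo ring of the second (primed) dihydrobenzofuran; F = 4-hydroxyphenyl of the styryl group on C6'. TIPS = triisopropylsilyl; dtbbpy = 4,4'-di-tert-butyl-2,2'-bipyridine; Bpin = 4,4,5,5-tetramethyl-1,3,2-dioxaborolan-2-yl; DIAD = diisopropyl azodicarboxylate; DIC = N,N'-diisopropylcarbodiimide.

Assumption: Rh2(S-PTTL)4 is taken to deliver the (2R) ether carbon in these insertions, so Rh2(R-PTTL)4 serves fragment 1 (2S) and Rh2(S-PTTL)4 fragment 2 (2'R); if the sense is the reverse, the two catalysts change places.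

**Route**

Step 1
Reactants: 1 vanillin
Product: 2 3-methoxy-4-(triisopropylsilyloxy)benzaldehyde
Conditions: TIPSCl, imidazole, DMF, rt
Reagents that add atoms: chlorotriisopropylsilane, CC(C)[Si](Cl)(C(C)C)C(C)C
Why: Imidazole-promoted O-silylation of the phenol gives an aryl TIPS ether that should withstand butyllithium, rhodium carbenes and zinc/nickel and is removed by fluoride at the end.

Step 2
Reactants: 2 3-methoxy-4-(triisopropylsilyloxy)benzaldehyde
Product: 3 [3-methoxy-4-(triisopropylsilyloxy)phenyl]methanol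
Conditions: NaBH4, MeOH/THF, 0 °C
Reagents that add atoms: none
Why: Borohydride reduction of the aldehyde is chemoselective and leaves the aryl silyl ether untouched.

Step 3
Reactants: 3 [3-methoxy-4-(triisopropylsilyloxy)phenyl]methanol (2.2 equiv); 4 2-bromoresorcinol
Product: 5 2-bromo-1,3-bis{[3-methoxy-4-(triisopropylsilyloxy)phenyl]methoxy}benzene
Conditions: PPh3, DIAD, THF, 0 °C to rt
Reagents that add atoms: none
Why: A double Mitsunobu etherification alkylates both acidic phenols with the activated primary benzylic alcohol under neutral conditions, avoiding a labile 4-silyloxybenzyl halide and any base that could cleave the aryl silyl ether.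

Step 4
Reactants: 5 2-bromo-1,3-bis{[3-methoxy-4-(triisopropylsilyloxy)phenyl]methoxy}benzene
Product: 7 methyl 2-(2,6-bis{[3-methoxy-4-(triisopropylsilyloxy)phenyl]methoxy}phenyl)-2-oxoacetate, via aryllithium 6 (not isolated)
Conditions: n-BuLi, THF, −78 °C; cannulated into dimethyl oxalate (3 equiv), THF, −78 °C; aq. NH4Cl
Reagents that add atoms: dimethyl oxalate, COC(=O)C(=O)OC
Why: Bromine–lithium exchange at −78 °C should outrun benzylic deprotonation and Wittig rearrangement, and inverse addition of the hindered aryllithium to excess oxalate diester stops at the α-keto ester (acylation of an organolithium).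

Step 5
Reactants: 7 methyl 2-(2,6-bis{[3-methoxy-4-(triisopropylsilyloxy)phenyl]methoxy}phenyl)-2-oxoacetate
Product: 9 methyl 2-diazo-2-(2,6-bis{[3-methoxy-4-(triisopropylsilyloxy)phenyl]methoxy}phenyl)acetate, via tosylhydrazone 8 (not isolated)
Conditions: TsNHNH2, toluene, 80 °C; then DBU, CH2Cl2, 0 °C to rt
Reagents that add atoms: p-toluenesulfonyl hydrazide, Cc1ccc(cc1)S(=O)(=O)NN
Why: Condensation of the activated keto group with tosylhydrazide and base-induced loss of sulfinate (Bamford–Stevens diazo synthesis) is the standard passage from aryl glyoxylates to aryldiazoacetates.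

Step 6
Reactants: 9 methyl 2-diazo-2-(2,6-bis{[3-methoxy-4-(triisopropylsilyloxy)phenyl]methoxy}phenyl)acetate
Product: 10 methyl (2S,3R)-2-[3-methoxy-4-(triisopropylsilyloxy)phenyl]-4-{[3-methoxy-4-(triisopropylsilyloxy)phenyl]methoxy}-2,3-dihydrobenzofuran-3-carboxylate (cis)
Conditions: Rh2(R-PTTL)4 (dirhodium tetrakis[N-phthaloyl-(R)-tert-leucinate], 1 mol %), toluene, −60 °C, slow addition of 9
Reagents that add atoms: none
Why: The dirhodium carboxylate expels N2 from 9 to give a donor/acceptor rhodium carbene at the future C3, which inserts into a benzylic C–H of one vanillyl ether through a concerted, asynchronous three-centre transition state with hydride-transfer character. The closest known reaction is the Rh2(PTTL)4-catalysed intramolecular C–H insertion of ortho-benzyloxy aryldiazoacetates to cis-2-aryl-2,3-dihydrobenzofuran-3-carboxylates. The O1–C2–C3–C3a–C7a ring closes by 1,5 insertion, with C2–C3 as the only new skeletal bond. C2 (S) is set by the chiral carboxylate ligands, which choose between the two enantiotopic ethers of the achiral carbene (the counterpart of carbene-face selection in the mono-ether series), and C3 follows as the kinetic cis ester. The step needs 1,5 site selectivity and enantiotopic-group selectivity: the first is secured by the five-membered transition state and a C–H bond activated by both the ether oxygen and the electron-rich ring A, the second by the catalyst, helped by the two ortho substituents, which hold the aryl ring perpendicular to the carbene plane as the insertion geometry demands. The ether that is not used stays on the C4 oxygen as its protecting group.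

Step 7
Reactants: 10 methyl (2S,3R)-cis ester
Product: 11 (2S,3R)-2-[3-methoxy-4-(triisopropylsilyloxy)phenyl]-4-{[3-methoxy-4-(triisopropylsilyloxy)phenyl]methoxy}-2,3-dihydrobenzofuran-3-carboxylic acid
Conditions: Me3SnOH, 1,2-dichloroethane, 80 °C; dilute aq. HCl wash
Reagents that add atoms: trimethyltin hydroxide, C[Sn](C)(C)O
Why: Trimethyltin hydroxide hydrolyses methyl esters under near-neutral conditions, so the aryl silyl ethers (and the phenoxide-triggered pathways they hold back at C2 and at the spare ether) should stay intact; any epimerisation at C3 is harmless because C3 becomes a radical next.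

Step 8
Reactants: 12 5-iodoresorcinol
Product: 13 1-iodo-3,5-bis(triisopropylsilyloxy)benzene
Conditions: TIPSCl (2.2 equiv), imidazole, DMF, rt
Reagents that add atoms: chlorotriisopropylsilane, CC(C)[Si](Cl)(C(C)C)C(C)C
Why: Imidazole-promoted silylation of both phenols gives the ring C iodide in the same protecting-group family as the rest of the molecule.

Step 9
Reactants: 11 (2S,3R)-acid; 13 1-iodo-3,5-bis(triisopropylsilyloxy)benzene
Product: 15 (2S,3S)-3-[3,5-bis(triisopropylsilyloxy)phenyl]-2-[3-methoxy-4-(triisopropylsilyloxy)phenyl]-4-{[3-methoxy-4-(triisopropylsilyloxy)phenyl]methoxy}-2,3-dihydrobenzofuran (trans), via phthalimidoyl ester 14 (not isolated)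
Conditions: N-hydroxyphthalimide, DIC, DMAP (cat.), CH2Cl2, rt; then 13, NiBr2(dme) (10 mol %), dtbbpy, Zn, DMA, rt
Reagents that add atoms: none
Why: In this nickel-catalysed decarboxylative cross-electrophile arylation, single-electron reduction of the redox-active ester releases CO2 and a planar benzylic C3 radical, which aryl-nickel should capture on the face away from ring A to give the trans (3S) product after reductive elimination; any minor cis isomer is removed here by chromatography.

Step 10
Reactants: 15 trans-2,3-diaryl-2,3-dihydrobenzofuran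
Product: 17 (2S,3S)-3-[3,5-bis(triisopropylsilyloxy)phenyl]-6-iodo-2-[3-methoxy-4-(triisopropylsilyloxy)phenyl]-4-{[3-methoxy-4-(triisopropylsilyloxy)phenyl]methoxy}-2,3-dihydrobenzofuran (fragment 1), via C6 pinacol boronate 16 (not isolated)
Conditions: [Ir(cod)OMe]2 (cat.), dtbbpy, B2pin2, THF, 80 °C; then CuI (10 mol %), 1,10-phenanthroline, KI, MeOH/THF/H2O, air, 80 °C
Reagents that add atoms: potassium iodide, [K+].[I-]
Why: Iridium-catalysed C–H borylation is sterically controlled and C6–H of ring B is the only aromatic C–H without an ortho substituent, and copper-catalysed iododeboronation then turns the boronate into the iodide in the same flask.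

Step 11
Reactants: 18 4-hydroxybenzaldehyde
Product: 19 4-(triisopropylsilyloxy)benzaldehyde
Conditions: TIPSCl, imidazole, DMF, rt
Reagents that add atoms: chlorotriisopropylsilane, CC(C)[Si](Cl)(C(C)C)C(C)C
Why: Imidazole-promoted O-silylation of the phenol, as in step 1.

Step 12
Reactants: 19 4-(triisopropylsilyloxy)benzaldehyde
Product: 20 [4-(triisopropylsilyloxy)phenyl]methanol
Conditions: NaBH4, MeOH/THF, 0 °C
Reagents that add atoms: none
Why: Chemoselective borohydride reduction of the aldehyde, as in step 2.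

Step 13
Reactants: 20 [4-(triisopropylsilyloxy)phenyl]methanol (2.2 equiv); 4 2-bromoresorcinol
Product: 21 2-bromo-1,3-bis{[4-(triisopropylsilyloxy)phenyl]methoxy}benzene
Conditions: PPh3, DIAD, THF, 0 °C to rt
Reagents that add atoms: none
Why: Double Mitsunobu etherification of the two phenols, as in step 3.

Step 14
Reactants: 21 2-bromo-1,3-bis{[4-(triisopropylsilyloxy)phenyl]methoxy}benzene
Product: 23 2-bromo-5-iodo-1,3-bis{[4-(triisopropylsilyloxy)phenyl]methoxy}benzene, via C5 pinacol boronate 22 (not isolated)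
Conditions: [Ir(cod)OMe]2 (cat.), dtbbpy, B2pin2, THF, 80 °C; then CuI (10 mol %), 1,10-phenanthroline, KI, MeOH/THF/H2O, air, 80 °C
Reagents that add atoms: potassium iodide, [K+].[I-]
Why: Sterically controlled iridium C–H borylation should take the only unhindered C–H (C5, para to bromine) and tolerates the aryl bromide, and copper-catalysed iododeboronation completes the formal meta-iodination.

Step 15
Reactants: 19 4-(triisopropylsilyloxy)benzaldehyde
Product: 24 4-(triisopropylsilyloxy)styrene
Conditions: Ph3PCH3Br, NaHMDS, THF, 0 °C to rt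
Reagents that add atoms: methyltriphenylphosphonium bromide, C[P+](c1ccccc1)(c1ccccc1)c1ccccc1.[Br-]
Why: Wittig methylenation of the aldehyde with the preformed non-stabilised ylide gives the terminal styrene without touching the silyl ether.

Step 16
Reactants: 23 2-bromo-5-iodo bis-ether; 24 4-(triisopropylsilyloxy)styrene
Product: 25 2-bromo-1,3-bis{[4-(triisopropylsilyloxy)phenyl]methoxy}-5-[(E)-2-(4-triisopropylsilyloxyphenyl)ethenyl]benzene
Conditions: Pd(OAc)2 (5 mol %), n-Bu4NCl, NaHCO3, DMF, 60 °C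
Reagents that add atoms: none
Why: In this Heck reaction zerovalent palladium inserts into the C–I bond far faster than into the C–Br bond flanked by two alkoxy groups, and syn insertion followed by syn β-hydride elimination gives the E-stilbene.

Step 17
Reactants: 25 (E)-bromostilbene
Product: 27 methyl 2-(2,6-bis{[4-(triisopropylsilyloxy)phenyl]methoxy}-4-[(E)-2-(4-triisopropylsilyloxyphenyl)ethenyl]phenyl)-2-oxoacetate, via aryllithium 26 (not isolated)
Conditions: n-BuLi, THF, −78 °C; cannulated into dimethyl oxalate (3 equiv), THF, −78 °C; aq. NH4Cl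
Reagents that add atoms: dimethyl oxalate, COC(=O)C(=O)OC
Why: Bromine–lithium exchange at −78 °C should be faster than carbolithiation of the stilbene or benzylic deprotonation, and acylation of the aryllithium by excess oxalate diester stops at the α-keto ester.

Step 18
Reactants: 27 α-keto ester
Product: 29 methyl 2-diazo-2-(2,6-bis{[4-(triisopropylsilyloxy)phenyl]methoxy}-4-[(E)-2-(4-triisopropylsilyloxyphenyl)ethenyl]phenyl)acetate, via tosylhydrazone 28 (not isolated)
Conditions: TsNHNH2, toluene, 80 °C; then DBU, CH2Cl2, 0 °C to rt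
Reagents that add atoms: p-toluenesulfonyl hydrazide, Cc1ccc(cc1)S(=O)(=O)NN
Why: Bamford–Stevens diazo synthesis from the tosylhydrazone, as in step 5.

Step 19
Reactants: 29 diazoester
Product: 30 methyl (2R,3S)-2-[4-(triisopropylsilyloxy)phenyl]-4-{[4-(triisopropylsilyloxy)phenyl]methoxy}-6-[(E)-2-(4-triisopropylsilyloxyphenyl)ethenyl]-2,3-dihydrobenzofuran-3-carboxylate (cis)
Conditions: Rh2(S-PTTL)4 (1 mol %), toluene, −60 °C, slow addition of 29
Reagents that add atoms: none
Why: The same enantioselective intramolecular 1,5 C–H insertion as in step 6, run with the mirror-image catalyst, should set C2' (R) by choosing the other enantiotopic ether, while the trans-disubstituted stilbene alkene is a poor partner for intermolecular cyclopropanation by a donor/acceptor carbene.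

Step 20
Reactants: 30 methyl (2R,3S)-cis ester
Product: 31 (2R,3S)-2-[4-(triisopropylsilyloxy)phenyl]-4-{[4-(triisopropylsilyloxy)phenyl]methoxy}-6-[(E)-2-(4-triisopropylsilyloxyphenyl)ethenyl]-2,3-dihydrobenzofuran-3-carboxylic acid (fragment 2)
Conditions: Me3SnOH, 1,2-dichloroethane, 80 °C; dilute aq. HCl wash
Reagents that add atoms: trimethyltin hydroxide, C[Sn](C)(C)O
Why: Near-neutral ester hydrolysis with trimethyltin hydroxide, as in step 7, keeps all aryl silyl ethers and the stilbene intact.

Step 21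
Reactants: 31 fragment 2 acid; 17 fragment 1 iodide
Product: 33 fully protected trimer: (2S,3S)-3-[3,5-bis(triisopropylsilyloxy)phenyl]-2-[3-methoxy-4-(triisopropylsilyloxy)phenyl]-4-{[3-methoxy-4-(triisopropylsilyloxy)phenyl]methoxy}-6-{(2R,3R)-2-[4-(triisopropylsilyloxy)phenyl]-4-{[4-(triisopropylsilyloxy)phenyl]methoxy}-6-[(E)-2-(4-triisopropylsilyloxyphenyl)ethenyl]-2,3-dihydrobenzofuran-3-yl}-2,3-dihydrobenzofuran, via phthalimidoyl ester 32 (not isolated)
Conditions: N-hydroxyphthalimide, DIC, DMAP (cat.), CH2Cl2, rt; then 17, NiBr2(dme) (10 mol %), dtbbpy, Zn, DMA, rt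
Reagents that add atoms: none
Why: The nickel-catalysed decarboxylative cross-electrophile arylation of step 9 is repeated: the planar benzylic C3' radical should be captured by the aryl-nickel formed at the unhindered C6–I bond on the face away from ring D, which sets C3' (R) trans to C2'.

Step 22
Reactants: 33 fully protected trimer
Product: 35 gnetin K, via desilylated bis-benzyl ether 34 (not isolated)
Conditions: TBAF (10 equiv), 1-octanethiol (20 equiv), degassed THF, 0 °C to rt; then AcOH
Reagents that add atoms: none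
Why: Fluoride desilylation frees all seven phenols, the two spare 4-hydroxybenzyl-type aryl ethers then fragment by 1,6-elimination to release the C4 and C4' phenols, and the thiol traps the resulting quinone methides by conjugate addition; any reversible phenoxide-induced opening at C2 or C2' recloses to the trans rings because C3 and C3' are untouched.

**Compound list**

1 | vanillin (4-hydroxy-3-methoxybenzaldehyde) | COc1cc(C=O)ccc1O | starting material
2 | 3-methoxy-4-(triisopropylsilyloxy)benzaldehyde | COc1cc(C=O)ccc1O[Si](C(C)C)(C(C)C)C(C)C | intermediate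
3 | [3-methoxy-4-(triisopropylsilyloxy)phenyl]methanol | COc1cc(CO)ccc1O[Si](C(C)C)(C(C)C)C(C)C | intermediate
4 | 2-bromoresorcinol | Oc1cccc(O)c1Br | starting material
5 | 2-bromo-1,3-bis{[3-methoxy-4-(triisopropylsilyloxy)phenyl]methoxy}benzene | COc1cc(COc2cccc(OCc3ccc(O[Si](C(C)C)(C(C)C)C(C)C)c(OC)c3)c2Br)ccc1O[Si](C(C)C)(C(C)C)C(C)C | intermediate
6 | 2,6-bis{[3-methoxy-4-(triisopropylsilyloxy)phenyl]methoxy}phenyllithium | COc1cc(COc2cccc(OCc3ccc(O[Si](C(C)C)(C(C)C)C(C)C)c(OC)c3)c2[Li])ccc1O[Si](C(C)C)(C(C)C)C(C)C | intermediate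
7 | methyl 2-(2,6-bis{[3-methoxy-4-(triisopropylsilyloxy)phenyl]methoxy}phenyl)-2-oxoacetate | COC(=O)C(=O)c1c(OCc2ccc(O[Si](C(C)C)(C(C)C)C(C)C)c(OC)c2)cccc1OCc1ccc(O[Si](C(C)C)(C(C)C)C(C)C)c(OC)c1 | intermediate
8 | N-tosylhydrazone of 7 | COC(=O)C(=NNS(=O)(=O)c1ccc(C)cc1)c1c(OCc2ccc(O[Si](C(C)C)(C(C)C)C(C)C)c(OC)c2)cccc1OCc1ccc(O[Si](C(C)C)(C(C)C)C(C)C)c(OC)c1 | intermediate
9 | methyl 2-diazo-2-(2,6-bis{[3-methoxy-4-(triisopropylsilyloxy)phenyl]methoxy}phenyl)acetate | COC(=O)C(=[N+]=[N-])c1c(OCc2ccc(O[Si](C(C)C)(C(C)C)C(C)C)c(OC)c2)cccc1OCc1ccc(O[Si](C(C)C)(C(C)C)C(C)C)c(OC)c1 | intermediate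
10 | methyl (2S,3R)-2-[3-methoxy-4-(triisopropylsilyloxy)phenyl]-4-{[3-methoxy-4-(triisopropylsilyloxy)phenyl]methoxy}-2,3-dihydrobenzofuran-3-carboxylate (cis) | COc1cc([C@H]2Oc3cccc(OCc4ccc(O[Si](C(C)C)(C(C)C)C(C)C)c(OC)c4)c3[C@H]2C(=O)OC)ccc1O[Si](C(C)C)(C(C)C)C(C)C | intermediate
11 | (2S,3R)-carboxylic acid corresponding to 10 | COc1cc([C@H]2Oc3cccc(OCc4ccc(O[Si](C(C)C)(C(C)C)C(C)C)c(OC)c4)c3[C@H]2C(=O)O)ccc1O[Si](C(C)C)(C(C)C)C(C)C | intermediate
12 | 5-iodoresorcinol | Oc1cc(O)cc(I)c1 | starting material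
13 | 1-iodo-3,5-bis(triisopropylsilyloxy)benzene | CC(C)[Si](Oc1cc(I)cc(O[Si](C(C)C)(C(C)C)C(C)C)c1)(C(C)C)C(C)C | intermediate
14 | 1,3-dioxoisoindolin-2-yl (phthalimidoyl) ester of acid 11 | COc1cc([C@H]2Oc3cccc(OCc4ccc(O[Si](C(C)C)(C(C)C)C(C)C)c(OC)c4)c3[C@H]2C(=O)ON2C(=O)c3ccccc3C2=O)ccc1O[Si](C(C)C)(C(C)C)C(C)C | intermediate
15 | (2S,3S)-3-[3,5-bis(triisopropylsilyloxy)phenyl]-2-[3-methoxy-4-(triisopropylsilyloxy)phenyl]-4-{[3-methoxy-4-(triisopropylsilyloxy)phenyl]methoxy}-2,3-dihydrobenzofuran (trans) | COc1cc([C@H]2Oc3cccc(OCc4ccc(O[Si](C(C)C)(C(C)C)C(C)C)c(OC)c4)c3[C@@H]2c2cc(O[Si](C(C)C)(C(C)C)C(C)C)cc(O[Si](C(C)C)(C(C)C)C(C)C)c2)ccc1O[Si](C(C)C)(C(C)C)C(C)C | intermediate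
16 | 6-Bpin derivative of 15 | COc1cc([C@H]2Oc3cc(B4OC(C)(C)C(C)(C)O4)cc(OCc4ccc(O[Si](C(C)C)(C(C)C)C(C)C)c(OC)c4)c3[C@@H]2c2cc(O[Si](C(C)C)(C(C)C)C(C)C)cc(O[Si](C(C)C)(C(C)C)C(C)C)c2)ccc1O[Si](C(C)C)(C(C)C)C(C)C | intermediate
17 | 6-iodo derivative of 15 (fragment 1) | COc1cc([C@H]2Oc3cc(I)cc(OCc4ccc(O[Si](C(C)C)(C(C)C)C(C)C)c(OC)c4)c3[C@@H]2c2cc(O[Si](C(C)C)(C(C)C)C(C)C)cc(O[Si](C(C)C)(C(C)C)C(C)C)c2)ccc1O[Si](C(C)C)(C(C)C)C(C)C | intermediate
18 | 4-hydroxybenzaldehyde | O=Cc1ccc(O)cc1 | starting material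
19 | 4-(triisopropylsilyloxy)benzaldehyde | O=Cc1ccc(O[Si](C(C)C)(C(C)C)C(C)C)cc1 | intermediate
20 | [4-(triisopropylsilyloxy)phenyl]methanol | OCc1ccc(O[Si](C(C)C)(C(C)C)C(C)C)cc1 | intermediate
21 | 2-bromo-1,3-bis{[4-(triisopropylsilyloxy)phenyl]methoxy}benzene | Brc1c(OCc2ccc(O[Si](C(C)C)(C(C)C)C(C)C)cc2)cccc1OCc1ccc(O[Si](C(C)C)(C(C)C)C(C)C)cc1 | intermediate
22 | 5-Bpin derivative of 21 | Brc1c(OCc2ccc(O[Si](C(C)C)(C(C)C)C(C)C)cc2)cc(B2OC(C)(C)C(C)(C)O2)cc1OCc1ccc(O[Si](C(C)C)(C(C)C)C(C)C)cc1 | intermediate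
23 | 2-bromo-5-iodo-1,3-bis{[4-(triisopropylsilyloxy)phenyl]methoxy}benzene | Brc1c(OCc2ccc(O[Si](C(C)C)(C(C)C)C(C)C)cc2)cc(I)cc1OCc1ccc(O[Si](C(C)C)(C(C)C)C(C)C)cc1 | intermediate
24 | 4-(triisopropylsilyloxy)styrene | C=Cc1ccc(O[Si](C(C)C)(C(C)C)C(C)C)cc1 | intermediate
25 | 2-bromo-1,3-bis{[4-(triisopropylsilyloxy)phenyl]methoxy}-5-[(E)-2-(4-triisopropylsilyloxyphenyl)ethenyl]benzene | Brc1c(OCc2ccc(O[Si](C(C)C)(C(C)C)C(C)C)cc2)cc(/C=C/c2ccc(O[Si](C(C)C)(C(C)C)C(C)C)cc2)cc1OCc1ccc(O[Si](C(C)C)(C(C)C)C(C)C)cc1 | intermediate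
26 | aryllithium from 25 (lithium in place of bromine) | [Li]c1c(OCc2ccc(O[Si](C(C)C)(C(C)C)C(C)C)cc2)cc(/C=C/c2ccc(O[Si](C(C)C)(C(C)C)C(C)C)cc2)cc1OCc1ccc(O[Si](C(C)C)(C(C)C)C(C)C)cc1 | intermediate
27 | methyl 2-(2,6-bis{[4-(triisopropylsilyloxy)phenyl]methoxy}-4-[(E)-2-(4-triisopropylsilyloxyphenyl)ethenyl]phenyl)-2-oxoacetate | COC(=O)C(=O)c1c(OCc2ccc(O[Si](C(C)C)(C(C)C)C(C)C)cc2)cc(/C=C/c2ccc(O[Si](C(C)C)(C(C)C)C(C)C)cc2)cc1OCc1ccc(O[Si](C(C)C)(C(C)C)C(C)C)cc1 | intermediate
28 | N-tosylhydrazone of 27 | COC(=O)C(=NNS(=O)(=O)c1ccc(C)cc1)c1c(OCc2ccc(O[Si](C(C)C)(C(C)C)C(C)C)cc2)cc(/C=C/c2ccc(O[Si](C(C)C)(C(C)C)C(C)C)cc2)cc1OCc1ccc(O[Si](C(C)C)(C(C)C)C(C)C)cc1 | intermediate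
29 | methyl 2-diazo-2-(2,6-bis{[4-(triisopropylsilyloxy)phenyl]methoxy}-4-[(E)-2-(4-triisopropylsilyloxyphenyl)ethenyl]phenyl)acetate | COC(=O)C(=[N+]=[N-])c1c(OCc2ccc(O[Si](C(C)C)(C(C)C)C(C)C)cc2)cc(/C=C/c2ccc(O[Si](C(C)C)(C(C)C)C(C)C)cc2)cc1OCc1ccc(O[Si](C(C)C)(C(C)C)C(C)C)cc1 | intermediate
30 | methyl (2R,3S)-2-[4-(triisopropylsilyloxy)phenyl]-4-{[4-(triisopropylsilyloxy)phenyl]methoxy}-6-[(E)-2-(4-triisopropylsilyloxyphenyl)ethenyl]-2,3-dihydrobenzofuran-3-carboxylate (cis) | CC(C)[Si](Oc1ccc([C@@H]2Oc3cc(/C=C/c4ccc(O[Si](C(C)C)(C(C)C)C(C)C)cc4)cc(OCc4ccc(O[Si](C(C)C)(C(C)C)C(C)C)cc4)c3[C@@H]2C(=O)OC)cc1)(C(C)C)C(C)C | intermediate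
31 | (2R,3S)-carboxylic acid corresponding to 30 (fragment 2) | CC(C)[Si](Oc1ccc([C@@H]2Oc3cc(/C=C/c4ccc(O[Si](C(C)C)(C(C)C)C(C)C)cc4)cc(OCc4ccc(O[Si](C(C)C)(C(C)C)C(C)C)cc4)c3[C@@H]2C(=O)O)cc1)(C(C)C)C(C)C | intermediate
32 | 1,3-dioxoisoindolin-2-yl (phthalimidoyl) ester of acid 31 | CC(C)[Si](Oc1ccc([C@@H]2Oc3cc(/C=C/c4ccc(O[Si](C(C)C)(C(C)C)C(C)C)cc4)cc(OCc4ccc(O[Si](C(C)C)(C(C)C)C(C)C)cc4)c3[C@@H]2C(=O)ON2C(=O)c3ccccc3C2=O)cc1)(C(C)C)C(C)C | intermediate
33 | fully protected trimer (2S,3S,2'R,3'R): seven TIPS ethers, vanillyl ether on O4, 4-silyloxybenzyl ether on O4' | COc1cc([C@H]2Oc3cc([C@@H]4c5c(OCc6ccc(O[Si](C(C)C)(C(C)C)C(C)C)cc6)cc(/C=C/c6ccc(O[Si](C(C)C)(C(C)C)C(C)C)cc6)cc5O[C@H]4c4ccc(O[Si](C(C)C)(C(C)C)C(C)C)cc4)cc(OCc4ccc(O[Si](C(C)C)(C(C)C)C(C)C)c(OC)c4)c3[C@@H]2c2cc(O[Si](C(C)C)(C(C)C)C(C)C)cc(O[Si](C(C)C)(C(C)C)C(C)C)c2)ccc1O[Si](C(C)C)(C(C)C)C(C)C | intermediate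
34 | desilylated trimer still carrying the 4-hydroxy-3-methoxybenzyl ether on O4 and the 4-hydroxybenzyl ether on O4' | COc1cc([C@H]2Oc3cc([C@@H]4c5c(OCc6ccc(O)cc6)cc(/C=C/c6ccc(O)cc6)cc5O[C@H]4c4ccc(O)cc4)cc(OCc4ccc(O)c(OC)c4)c3[C@@H]2c2cc(O)cc(O)c2)ccc1O | intermediate
35 | gnetin K: (2S,3S)-3-(3,5-dihydroxyphenyl)-2-(4-hydroxy-3-methoxyphenyl)-6-{(2R,3R)-4-hydroxy-2-(4-hydroxyphenyl)-6-[(E)-2-(4-hydroxyphenyl)ethenyl]-2,3-dihydrobenzofuran-3-yl}-2,3-dihydrobenzofuran-4-ol | COc1cc([C@H]2Oc3cc([C@@H]4c5c(O)cc(/C=C/c6ccc(O)cc6)cc5O[C@H]4c4ccc(O)cc4)cc(O)c3[C@@H]2c2cc(O)cc(O)c2)ccc1O | target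

**Step count and risks**

Total: 22 steps. Longest linear sequence: 11 steps (steps 1–7, 9, 10, 21, 22 from vanillin; the branch from 4-hydroxybenzaldehyde through steps 11–14, 16–22 is equally long).

Steps most likely to fail:

1. Step 21 (fragment union). The stabilised, hindered C3' benzylic radical, or ester 32 itself, may be reduced at the zinc surface faster than the bulky aryl-nickel captures it, ending in hydrodecarboxylation or radical dimerisation. The fallback makes the aryl partner the nucleophile, so that no metallic reductant is present during coupling. It sets out from iodide 17, which is converted with zinc dust and LiCl in THF at 40 °C into the arylzinc iodide F1 and decanted from excess zinc. Acid 31 is converted as before into the phthalimidoyl ester 32, which is now isolated, and 32 is coupled with F1 under NiCl2(dme)/dtbbpy in THF/DMF at rt (decarboxylative Negishi-type arylation). The same trans-selective radical capture should apply, and the fallback comes back to the route at 33.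

2. Step 6 (and its mirror image, step 19). The twisted, doubly ortho-substituted carbene may sit differently in the chiral pocket than the mono-ether carbenes for which the catalyst is known, eroding the choice between the two enantiotopic ethers. The fallback moves the burden of enantiopurity from the catalyst to a classical resolution. It sets out from acid 11 of insufficient enantiomeric purity, which is combined with 1-phenylethylamine (the enantiomer giving the less soluble salt with the 2S,3R acid); the salt F2 is recrystallised to constant rotation and the acid is liberated with cold dilute aqueous KHSO4, returning to the route at 11. The same treatment with the amine of the required handedness would serve acid 31.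

3. Step 22 (global deprotection). The two quinone methides released in the basic fluoride medium may C-alkylate the electron-rich polyphenolate product, or the ether fragmentation may stall once the medium is buffered. The fallback separates silyl removal from ether fragmentation and destroys the quinone methides reductively. It sets out from 33, which is desilylated with Et3N·3HF in THF at rt; no phenoxide is formed, so the bis-benzyl ether 34 can be isolated and purified. Compound 34 is then treated with excess NaBH4 in degassed THF/MeOH containing a little aqueous NaOH at 0 °C to rt. The 1,6-elimination proceeds under these conditions and each quinone methide is reduced at once to the corresponding cresol, returning to the route at 35.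

**Further compounds**

F1 | step 21 | arylzinc iodide from 17 (ZnI in place of iodine at C6) | COc1cc([C@H]2Oc3cc([Zn]I)cc(OCc4ccc(O[Si](C(C)C)(C(C)C)C(C)C)c(OC)c4)c3[C@@H]2c2cc(O[Si](C(C)C)(C(C)C)C(C)C)cc(O[Si](C(C)C)(C(C)C)C(C)C)c2)ccc1O[Si](C(C)C)(C(C)C)C(C)C
F2 | step 6 | 1-phenylethylammonium salt of acid 11 (configuration of the amine not encoded in the SMILES) | COc1cc([C@H]2Oc3cccc(OCc4ccc(O[Si](C(C)C)(C(C)C)C(C)C)c(OC)c4)c3[C@H]2C(=O)[O-])ccc1O[Si](C(C)C)(C(C)C)C(C)C.CC([NH3+])c1ccccc1
F0 | step 22 | none | none
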